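**Retrosynthetic overview**

1. Manniflavanone 21 ⇐ nona-O-benzyl ether 20 by global hydrogenolysis (last step).
2. 20 ⇐ silyl enol ether 16 + 3,4-bis(benzyloxy)benzaldehyde 17: one fluoride-chain annulation forms C2–C3 (aldol) and O1–C8a (SNAr), closes ring C of the flavanone unit and sets C2/C3. Enabling feature: in ring A of the flavanone unit, C8a is ortho to the C4a–C4(=O) aryl ketone and meta to both ring-A oxygens (C5, C7), so a C8a–F bond behaves as a vinylogous acyl fluoride; C3 is a doubly activated methylene between C4=O and C8'' of the taxifolin ring A; O1 therefore arrives with the aldehyde.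
3. 16 ⇐ deoxybenzoin 15 ⇐ Pd-catalysed α-arylation (C3–C8'' bond) of methyl ketone 11, as enol silane 13, with 8-bromo-penta-O-benzyltaxifolin 7.
4. 7 ⇐ (2R,3R)-taxifolin 1 (chiral pool: supplies C2'', C3'' and the three rings of the lower unit); 11 ⇐ 5-fluororesorcinol 8.
5. Ring order: all rings of the taxifolin unit and all benzene rings are bought; ring C of the flavanone unit is the only ring built (step 9).

Key step: step 9

Remark: (2R,3R)-taxifolin, 5-fluororesorcinol, 3,4-bis(benzyloxy)benzaldehyde and O-allyl-N-(9-anthracenylmethyl)cinchonidinium or -cinchoninium bromide are taken as commercial; the catalyst fluoride is made from the bromide by anion exchange on a fluoride-form resin just before use.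

Numbering: flavanone-unit atoms carry plain locants (O1, C2, C3, C4, C4a, C5–C8, C8a); taxifolin-unit atoms carry double primes in the biflavonoid compounds.

**Step 1**
Reactants: 1 (2R,3R)-taxifolin; 2 benzyl bromide
Product: 3 (2R,3R)-5,7-bis(benzyloxy)-2-[3,4-bis(benzyloxy)phenyl]-3-hydroxychroman-4-one
Conditions: BnBr (5 equiv), K2CO3, DMF, N2, 25 → 45 °C
Reagents that add atoms: benzyl bromide, BrCc1ccccc1
Why: Williamson etherification of the four phenols (the chelated 5-OH reacts last), which should leave the non-acidic 3-OH and the C2/C3 stereocenters untouched under the mild carbonate base when air is excluded.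

**Step 2**
Reactants: 3 tetra-O-benzyltaxifolin; 4 benzyl 2,2,2-trichloroacetimidate
Product: 5 (2R,3R)-3,5,7-tris(benzyloxy)-2-[3,4-bis(benzyloxy)phenyl]chroman-4-one
Conditions: imidate (1.5 equiv), TfOH (5 mol%), CH2Cl2/cyclohexane, 0 °C
Reagents that add atoms: benzyl 2,2,2-trichloroacetimidate, ClC(Cl)(Cl)C(=N)OCc1ccccc1
Why: Acid-catalysed O-benzylation with a trichloroacetimidate, the usual method for base-sensitive α-hydroxy carbonyl compounds, should cap the 3-OH without breaking the C3–O bond, so that C3 keeps its configuration and the α-ketol is neither epimerised nor oxidised.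

**Step 3**
Reactants: 5 penta-O-benzyltaxifolin; 6 N-bromosuccinimide
Product: 7 (2R,3R)-8-bromo-3,5,7-tris(benzyloxy)-2-[3,4-bis(benzyloxy)phenyl]chroman-4-one
Conditions: NBS (1.05 equiv), CH2Cl2, −20 → 0 °C, dark
Reagents that add atoms: N-bromosuccinimide, O=C1CCC(=O)N1Br
Why: Electrophilic aromatic bromination should occur at C8, the ring-A position flanked by O1 and only one benzyloxy group, in preference to the more crowded C6 between two benzyloxy groups (the regiochemistry usual for fully O-alkylated 5,7-dioxygenated flavonoids) and to the less electron-rich catechol ring.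

**Step 4**
Reactants: 8 5-fluororesorcinol; 2 benzyl bromide
Product: 9 1,3-bis(benzyloxy)-5-fluorobenzene
Conditions: BnBr (2.2 equiv), K2CO3, acetone, reflux
Reagents that add atoms: benzyl bromide, BrCc1ccccc1
Why: Williamson etherification of both phenols; no stereocenter is involved.

**Step 5**
Reactants: 9 1,3-bis(benzyloxy)-5-fluorobenzene; 10 acetic anhydride
Product: 11 1-[2,4-bis(benzyloxy)-6-fluorophenyl]ethanone
Conditions: Ac2O, Sc(OTf)3 (10 mol%), MeNO2, 50 °C
Reagents that add atoms: acetic anhydride, CC(=O)OC(C)=O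
Why: Catalytic Friedel–Crafts acylation should enter para to one benzyloxy group and ortho to the other (the position next to fluorine), as in resorcinol diethers, the site between the two benzyloxy groups being the more hindered one, while the catalytic Sc(OTf)3 spares the benzyl ethers.

**Step 6**
Reactants: 11 fluoro-acetophenone; 12 trimethylsilyl triflate
Product: 13 {1-[2,4-bis(benzyloxy)-6-fluorophenyl]ethenyloxy}trimethylsilane
Conditions: TMSOTf, Et3N, CH2Cl2, 0 °C
Reagents that add atoms: trimethylsilyl triflate, C[Si](C)(C)OS(=O)(=O)C(F)(F)F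
Why: Soft enolisation and O-silylation of the methyl ketone should give the terminal silyl enol ether needed as the neutral enolate source for the coupling.

**Step 7**
Reactants: 7 8-bromo-penta-O-benzyltaxifolin; 13 silyl enol ether
Product: 15 (2R,3R)-8-{2-[2,4-bis(benzyloxy)-6-fluorophenyl]-2-oxoethyl}-3,5,7-tris(benzyloxy)-2-[3,4-bis(benzyloxy)phenyl]chroman-4-one, via tributyltin enolate 14 (not isolated)
Conditions: Pd(OAc)2 (5 mol%), P(t-Bu)3 (10 mol%), Bu3SnF (1.5 equiv), toluene, 85 °C
Reagents that add atoms: silyl enol ether 13, C=C(O[Si](C)(C)C)c1c(F)cc(OCc2ccccc2)cc1OCc1ccccc1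
Why: Palladium-catalysed ketone α-arylation through a tin enolate: fluoride transfers the enolate from silicon to tin, zerovalent palladium adds into the C8–Br bond, transmetalation and reductive elimination form the C8''–C3 bond, and the absence of a Brønsted base should protect the epimerisable C2''/C3'' pair; no new stereocenter.

**Step 8**
Reactants: 15 deoxybenzoin; 12 trimethylsilyl triflate
Product: 16 (2R,3R)-8-{(Z)-2-[2,4-bis(benzyloxy)-6-fluorophenyl]-2-(trimethylsilyloxy)ethenyl}-3,5,7-tris(benzyloxy)-2-[3,4-bis(benzyloxy)phenyl]chroman-4-one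
Conditions: TMSOTf (1.1 equiv), Et3N, CH2Cl2, −20 → 0 °C; non-aqueous work-up, used crude
Reagents that add atoms: trimethylsilyl triflate, C[Si](C)(C)OS(=O)(=O)C(F)(F)F
Why: Soft enolisation should silylate only the doubly activated methylene (α to the aryl ketone and benzylic), which is far more acidic than the α-alkoxy C3''–H of the chromanone, and should give the Z enol ether with the two aryl groups trans; this fixes the enolate position for the key step.

**Step 9**
Reactants: 16 Z silyl enol ether; 17 3,4-bis(benzyloxy)benzaldehyde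
Product: 20 nona-O-benzylmanniflavanone, via ammonium enolate 18 (not isolated), via ammonium aldolate 19 (not isolated)
Conditions: O-allyl-N-(9-anthracenylmethyl)cinchonidinium or -cinchoninium fluoride (10 mol%, whichever series gives the drawn configuration at C2), 17 (1.3 equiv), THF, 4 Å MS, −40 → 20 °C, then AcOH quench at −20 °C
Reagents that add atoms: 3,4-bis(benzyloxy)benzaldehyde, O=Cc1ccc(OCc2ccccc2)c(OCc2ccccc2)c1
Why: Proposed new method: fluoride from the ion pair cleaves the O–Si bond of 16 to give the ammonium enolate 18, whose C3 adds to the aldehyde carbon of 17 (C2–C3 bond) to give aldolate 19, whose alkoxide oxygen attacks C8a of the fluoroarene and expels fluoride (O1–C8a bond), so that the leaving group is itself the chain carrier that desilylates the next molecule of 16 and only Me3SiF is formed; the closest known reaction types are the chiral quaternary ammonium fluoride-catalysed Mukaiyama aldol addition of silyl enol ethers and the fluoride-catalysed SNAr etherification of silyl ethers with activated fluoroarenes, here joined in one chain. The pyranone ring (O1, C2, C3, C4, C4a, C8a) closes by a 6-endo-trig addition–elimination at C8a, the Meisenheimer intermediate being stabilised by the C4 carbonyl through C4a while both ring-A benzyloxy groups are meta to C8a and do not oppose the attack. C2 (R) should be set by Re-face attack on the aldehyde inside the contact ion pair with the chiral cation and is carried unchanged through the ring closure because the C2–O1 bond is never broken; whether the aldol addition or, if the aldol is reversible (Curtin–Hammett), the ring closure is selectivity-determining, both take place within the chiral ion pair. C3 (S) is not set kinetically: its hydrogen is acidic and should equilibrate under the enolate/fluoride conditions to the 2,3-trans isomer with both aryl groups equatorial. The step needs site selectivity (enolate only at C3, fixed by the position of the silyl enol ether; fluoride displaced rather than the C5 benzyloxy group, fluoride being by far the better nucleofuge in an addition-limited SNAr), suppression of β-elimination to the α-aryl chalcone (base is only ever present in catalytic amount), and facial selectivity at C2, for which the cation is taken as the pseudo-enantiomer that delivers 2R.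

**Step 10**
Reactants: 20 nona-O-benzylmanniflavanone
Product: 21 manniflavanone
Conditions: H2 (1 atm), Pd(OH)2/C, THF/MeOH, 20 °C
Reagents that add atoms: none
Why: Hydrogenolysis of the nine benzyl ethers under neutral conditions should free all phenols and the 3''-OH without touching the four stereocenters; the aryl ketones and the benzylic C2–O1 bonds react much more slowly, so the reaction is stopped at the calculated uptake.

**Compound list**

1 | (2R,3R)-taxifolin | O=C1c2c(O)cc(O)cc2O[C@H](c2ccc(O)c(O)c2)[C@H]1O | starting material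
2 | benzyl bromide | BrCc1ccccc1 | starting material
3 | (2R,3R)-5,7-bis(benzyloxy)-2-[3,4-bis(benzyloxy)phenyl]-3-hydroxychroman-4-one | O=C1c2c(OCc3ccccc3)cc(OCc3ccccc3)cc2O[C@H](c2ccc(OCc3ccccc3)c(OCc3ccccc3)c2)[C@H]1O | intermediate
4 | benzyl 2,2,2-trichloroacetimidate | ClC(Cl)(Cl)C(=N)OCc1ccccc1 | starting material
5 | (2R,3R)-3,5,7-tris(benzyloxy)-2-[3,4-bis(benzyloxy)phenyl]chroman-4-one | O=C1c2c(OCc3ccccc3)cc(OCc3ccccc3)cc2O[C@H](c2ccc(OCc3ccccc3)c(OCc3ccccc3)c2)[C@H]1OCc1ccccc1 | intermediate
6 | N-bromosuccinimide | O=C1CCC(=O)N1Br | starting material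
7 | (2R,3R)-8-bromo-3,5,7-tris(benzyloxy)-2-[3,4-bis(benzyloxy)phenyl]chroman-4-one | O=C1c2c(OCc3ccccc3)cc(OCc3ccccc3)c(Br)c2O[C@H](c2ccc(OCc3ccccc3)c(OCc3ccccc3)c2)[C@H]1OCc1ccccc1 | intermediate
8 | 5-fluororesorcinol | Oc1cc(O)cc(F)c1 | starting material
9 | 1,3-bis(benzyloxy)-5-fluorobenzene | Fc1cc(OCc2ccccc2)cc(OCc2ccccc2)c1 | intermediate
10 | acetic anhydride | CC(=O)OC(C)=O | starting material
11 | 1-[2,4-bis(benzyloxy)-6-fluorophenyl]ethanone | CC(=O)c1c(F)cc(OCc2ccccc2)cc1OCc1ccccc1 | intermediate
12 | trimethylsilyl triflate | C[Si](C)(C)OS(=O)(=O)C(F)(F)F | starting material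
13 | {1-[2,4-bis(benzyloxy)-6-fluorophenyl]ethenyloxy}trimethylsilane | C=C(O[Si](C)(C)C)c1c(F)cc(OCc2ccccc2)cc1OCc1ccccc1 | intermediate
14 | tributyl{1-[2,4-bis(benzyloxy)-6-fluorophenyl]ethenyloxy}stannane (tin enolate) | C=C(O[Sn](CCCC)(CCCC)CCCC)c1c(F)cc(OCc2ccccc2)cc1OCc1ccccc1 | intermediate (not isolated)
15 | (2R,3R)-8-{2-[2,4-bis(benzyloxy)-6-fluorophenyl]-2-oxoethyl}-3,5,7-tris(benzyloxy)-2-[3,4-bis(benzyloxy)phenyl]chroman-4-one | O=C1c2c(OCc3ccccc3)cc(OCc3ccccc3)c(CC(=O)c3c(F)cc(OCc4ccccc4)cc3OCc3ccccc3)c2O[C@H](c2ccc(OCc3ccccc3)c(OCc3ccccc3)c2)[C@H]1OCc1ccccc1 | intermediate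
16 | Z trimethylsilyl enol ether of 15 | O=C1c2c(OCc3ccccc3)cc(OCc3ccccc3)c(/C=C(\O[Si](C)(C)C)c3c(F)cc(OCc4ccccc4)cc3OCc3ccccc3)c2O[C@H](c2ccc(OCc3ccccc3)c(OCc3ccccc3)c2)[C@H]1OCc1ccccc1 | intermediate
17 | 3,4-bis(benzyloxy)benzaldehyde | O=Cc1ccc(OCc2ccccc2)c(OCc2ccccc2)c1 | starting material
18 | enolate of 15 as ion pair with the catalyst cation (anion shown) | O=C1c2c(OCc3ccccc3)cc(OCc3ccccc3)c(/C=C(\[O-])c3c(F)cc(OCc4ccccc4)cc3OCc3ccccc3)c2O[C@H](c2ccc(OCc3ccccc3)c(OCc3ccccc3)c2)[C@H]1OCc1ccccc1 | intermediate (not isolated)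
19 | (2R,3S)-aldolate, flavanone numbering, as ion pair with the catalyst cation (anion shown) | O=C1c2c(OCc3ccccc3)cc(OCc3ccccc3)c([C@H](C(=O)c3c(F)cc(OCc4ccccc4)cc3OCc3ccccc3)[C@@H]([O-])c3ccc(OCc4ccccc4)c(OCc4ccccc4)c3)c2O[C@H](c2ccc(OCc3ccccc3)c(OCc3ccccc3)c2)[C@H]1OCc1ccccc1 | intermediate (not isolated)
20 | nona-O-benzylmanniflavanone: (2R,3S)-5,7-bis(benzyloxy)-2-[3,4-bis(benzyloxy)phenyl]-3-{(2R,3R)-3,5,7-tris(benzyloxy)-2-[3,4-bis(benzyloxy)phenyl]-4-oxochroman-8-yl}chroman-4-one | O=C1c2c(OCc3ccccc3)cc(OCc3ccccc3)c([C@@H]3C(=O)c4c(OCc5ccccc5)cc(OCc5ccccc5)cc4O[C@H]3c3ccc(OCc4ccccc4)c(OCc4ccccc4)c3)c2O[C@H](c2ccc(OCc3ccccc3)c(OCc3ccccc3)c2)[C@H]1OCc1ccccc1 | intermediate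
21 | manniflavanone (2R,3S,2''R,3''R) | O=C1c2c(O)cc(O)c([C@@H]3C(=O)c4c(O)cc(O)cc4O[C@H]3c3ccc(O)c(O)c3)c2O[C@H](c2ccc(O)c(O)c2)[C@H]1O | target

**Step count and risks**

Total step count: 10. Longest linear sequence: 7 steps (1 → 3 → 5 → 7 → 15 → 16 → 20 → 21; the branch from 8 through 9, 11 and 13 is equally long).

Steps most likely to fail:

1. Step 9 (Proposed new method). Retro-aldol cleavage or β-elimination of the aldolate may outrun the ring closure. The chiral cation may give poor facial selectivity at C2, or be mismatched with the resident stereocenters. The basic chain carrier may erode C2 through reversible opening of the new pyranone ring. The fallback sets out from 16 and uses known reactions stepwise. A Mukaiyama aldol addition of 16 to 17 (BF3·OEt2, CH2Cl2, −78 °C) should give the β-hydroxy ketone F1 as a mixture at the two new carbons. K2CO3 in DMF at 20 °C then closes the ring by intramolecular SNAr, with equilibration of C3 to the trans series. This gives 20 together with its (2S,3R)-diastereomer F2. Because the taxifolin unit is enantiopure, the two are diastereomers and should be separable by chromatography; the route is rejoined at 20.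

2. Step 7. Oxidative addition and transmetalation at the doubly ortho-substituted C8–Br bond may be slow, so that protodebromination and hydrolysis of the tin enolate take over. The fallback sets out from 7 and builds the C4–C4a bond instead of the C3–C8'' bond.
   - Stille coupling of 7 with (Z)-1-ethoxy-2-(tributylstannyl)ethene [Pd(PPh3)4, toluene, 100 °C] should give the enol ether F3.
   - Aqueous HCl in THF hydrolyses it to the arylacetaldehyde F4.
   - In parallel, 9 is brominated (NBS, MeCN, 0 °C) to the aryl bromide F5, which is converted by Br/Mg exchange (i-PrMgCl·LiCl, THF, −20 °C) into the aryl Grignard reagent F6.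
   - Addition of this reagent to F4 at −78 °C, where the aldehyde should react before the hindered vinylogous-ester ketone, gives the secondary alcohol F7.
   - Dess–Martin oxidation returns to the route at 15.

3. Step 10. Removal of nine benzyl groups may stall on poorly soluble, partly deprotected material, and prolonged exposure may open the benzylic C2–O1 bonds by hydrogenolysis. The fallback sets out from 20 and replaces hydrogenolysis by Lewis-acid debenzylation with a cation scavenger (BCl3, pentamethylbenzene, CH2Cl2, −78 °C), which should give 21 directly; it makes no new compound (none F0).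

**Further compounds**

F1 | step 9 | β-hydroxy ketone from 16 and 17 (mixture of diastereomers at the two new carbons) | O=C1c2c(OCc3ccccc3)cc(OCc3ccccc3)c(C(C(=O)c3c(F)cc(OCc4ccccc4)cc3OCc3ccccc3)C(O)c3ccc(OCc4ccccc4)c(OCc4ccccc4)c3)c2O[C@H](c2ccc(OCc3ccccc3)c(OCc3ccccc3)c2)[C@H]1OCc1ccccc1
F2 | step 9 | (2S,3R,2''R,3''R)-diastereomer of 20 | O=C1c2c(OCc3ccccc3)cc(OCc3ccccc3)c([C@H]3C(=O)c4c(OCc5ccccc5)cc(OCc5ccccc5)cc4O[C@@H]3c3ccc(OCc4ccccc4)c(OCc4ccccc4)c3)c2O[C@H](c2ccc(OCc3ccccc3)c(OCc3ccccc3)c2)[C@H]1OCc1ccccc1
F3 | step 7 | (2R,3R)-8-[(Z)-2-ethoxyethenyl]-3,5,7-tris(benzyloxy)-2-[3,4-bis(benzyloxy)phenyl]chroman-4-one | O=C1c2c(OCc3ccccc3)cc(OCc3ccccc3)c(/C=C\OCC)c2O[C@H](c2ccc(OCc3ccccc3)c(OCc3ccccc3)c2)[C@H]1OCc1ccccc1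
F4 | step 7 | (2R,3R)-8-(2-oxoethyl)-3,5,7-tris(benzyloxy)-2-[3,4-bis(benzyloxy)phenyl]chroman-4-one | O=C1c2c(OCc3ccccc3)cc(OCc3ccccc3)c(CC=O)c2O[C@H](c2ccc(OCc3ccccc3)c(OCc3ccccc3)c2)[C@H]1OCc1ccccc1
F5 | step 7 | 1,5-bis(benzyloxy)-2-bromo-3-fluorobenzene | Brc1c(F)cc(OCc2ccccc2)cc1OCc1ccccc1
F6 | step 7 | [2,4-bis(benzyloxy)-6-fluorophenyl]magnesium chloride | Cl[Mg]c1c(F)cc(OCc2ccccc2)cc1OCc1ccccc1
F7 | step 7 | (2R,3R)-8-{2-[2,4-bis(benzyloxy)-6-fluorophenyl]-2-hydroxyethyl}-3,5,7-tris(benzyloxy)-2-[3,4-bis(benzyloxy)phenyl]chroman-4-one (both carbinol epimers) | O=C1c2c(OCc3ccccc3)cc(OCc3ccccc3)c(CC(O)c3c(F)cc(OCc4ccccc4)cc3OCc3ccccc3)c2O[C@H](c2ccc(OCc3ccccc3)c(OCc3ccccc3)c2)[C@H]1OCc1ccccc1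
F0 | step 10 | none | none
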